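Two flasks, one enzyme.

| setting | red | blue |
|---|---|---|
| substrate | 20 mM | 20 mM |
| free enzyme | 2.0 µM | 2.0 µM |
| temperature | 25 °C | 10 °C |
| time | 6.0 min | 6.0 min |

1. the flask that comes out highest in amount of product, in percent of the substrate charged, or "all alike" when all lie within 1.5 percentage points (red / blue / all alike)
2. product at the end, in percent of the substrate charged, red
3. product at the end, in percent of the substrate charged, blue

- a species is counted by the substrate in it: one homo dimer counts as two
- for a step with 2 of a species take k times the square, and two of it per event
- all constants are for 25 °C and move with temperature by the activation energies and enthalpies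

    free enzyme → spent catalyst (k1 = 0.0020 s⁻¹, Ea1 = 82.0 kJ mol⁻¹)
    2 substrate → homo dimer (k2 = 0.17 L mol⁻¹ s⁻¹, Ea2 = 53.0 kJ mol⁻¹)
    substrate + free enzyme → product + free enzyme, rate k3*[substrate]*[free enzyme]/(1 + ([substrate]/Km3) + ([substrate]/Ksi3)^2) (Km3 = 18 mM, Ksi3 = 7.1 mM, k3 = 17000 L mol⁻¹ s⁻¹, Ea3 = 12.0 kJ mol⁻¹)
    substrate ⇌ dormant form (K4 = 0.27, k4 = 0.0013 s⁻¹, Ea4 = 93.0 kJ mol⁻¹, ΔH4 = −9.00 kJ mol⁻¹)
    free enzyme → unfolded enzyme (k5 = 2.9 × 10⁻⁴ s⁻¹, Ea5 = 262 kJ mol⁻¹)
    (constants at 25 °C)

- Free enzyme turns substrate into product while pairs of substrate form homo dimer, so I asked how the substrate divides between these two ways, setting the dormant form aside and letting the substrate run to its end.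
- Dividing the catalytic rate by the substrate's loss to dimer gave a split, or selectivity factor, S = G/([substrate]·D), where D is the denominator of the catalytic law and G is 100 mM: the split constant, the catalytic constant times [free enzyme] over two times the dimerisation constant, which is the value of [substrate]·D at which the two ways run level.
- In red, S was 0.498 at the charge, so dimer led at first, but at half the charge S was 2.83.
- The share going to product is S/(1+S), which was 33.2% at the charge and 73.9% at 10.0 mM of substrate, and it tends to a whole as the substrate vanishes; Simpson's rule over these points gave red 71.4%.
- Cooling to blue slows dimerisation by 3.1 and catalysis by 1.29, the same factor raised to the ratio of activation energies, so dimerisation slows more and every S grows by 2.40. Blue came to 83.8%.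
- One link I could reforge was G held at the charged enzyme: free enzyme decays first-order by its two loss steps, and at the starting rate red reaches half the charge in 0.818 min, keeping 89.4% of its free enzyme. Scaling S at that point gave red 70.0%.
- In blue the same reckoning took 1.73 min and kept 96.4%, which gave 83.6%.
- The forecast gave red 69.5% and blue 78.5%, with blue highest, holding that cooling “cuts dimerisation, dormancy and especially enzyme death much more”; my blue stood higher than its figure, by 5.1 percentage points.
- Red ended at 68.6% and blue at 81.3%, so blue came out highest, as forecast, with homo dimer at 27.9% in red against 16.3% in blue. A neighbour of red was charged with 0.0080 mM of free enzyme, which lifts the split constant to 400 mM. The same reckoning, with half the charge reached in 0.410 min, gives 88.7%. That neighbour held 88.3% product after 6.00 min.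

(The numbers of this flask were chosen freely; the rest is arithmetic.)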